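**Retrosynthetic overview**
1. Target 12 is the stearate of benzylic alcohol 10, so the ester C–O bond is made last from stearoyl chloride 11; 10 comes from methyl ester 9 by hydride reduction.
2. The C4=C5 styrene bond of 9 is traced back to sulfoxide 8 and sulfide 7, so sulfur on C5 serves as a traceless handle.
3. The strategy rests on the oxepine ring of the 1-benzoxepine (O1, C2, C3, C4, C5, C5a, C9a), the only ring to be built. Its O1–C9a–C5a–C5 segment is the frame of an ortho-quinone methide (nucleophilic O1, electrophilic C5), and its C2–C3(=CH2)–C4 segment is a three-carbon unit that already holds the exocyclic methylene.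
4. Ring 7 is therefore cut at C4–C5 and O1–C2 into dithioacetal 3 and the bifunctional allylsilane 4; in the forward sense C4–C5 forms first and O1–C2 closes the ring in the same step.
5. Dithioacetal 3 comes from aldehyde 1 and thiophenol 2.

Key step: step 2

Remark: the target has no stereocentre. The C5 centre formed in step 2 and the sulfur centre of 8 are carried without control and vanish in step 4; compounds 6, 7 and 8 are racemic.

**Step 1**
Reactants: 1 methyl 3-formyl-4-hydroxybenzoate; 2 thiophenol (2.2 equiv)
Product: 3 methyl 3-[bis(phenylsulfanyl)methyl]-4-hydroxybenzoate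
Conditions: BF3·OEt2 (20 mol %), 4 Å molecular sieves, CH2Cl2, 0 → 23 °C
Reagents that add atoms: none
Why: Lewis-acid-catalysed dithioacetalisation, in which BF3 activates the formyl group and two thiophenol additions with loss of water (taken up by the sieves) give the S,S-acetal, while the methyl ester and the phenol stay untouched.

**Step 2**
Reactants: 3 methyl 3-[bis(phenylsulfanyl)methyl]-4-hydroxybenzoate; 4 [2-(chloromethyl)prop-2-en-1-yl]trimethylsilane (1.5 equiv)
Product: 7 methyl 3-methylidene-5-(phenylsulfanyl)-2,3,4,5-tetrahydro-1-benzoxepine-7-carboxylate (racemic), via thio-ortho-quinone methide 5 (not isolated), via open-chain allylic chloride 6 (not isolated)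
Conditions: SnCl4 (1.1 equiv), CH2Cl2, −78 °C; then in the same flask DMF (dilution to about 0.01 M), MeSO2SMe (1.2 equiv), Cs2CO3 (6 equiv), −78 → 40 °C
Reagents that add atoms: none
Why: Proposed new method: SnCl4 removes one benzenethiolate from 3 to give the sulfur-stabilised cation that is the O-metallated form of thio-ortho-quinone methide 5; the CH2 terminus of allylsilane 4 adds to its benzylic carbon (bond C4–C5), the tertiary beta-silyl cation loses Me3Si+ to leave the 1,1-disubstituted alkene of 6, and after DMF has tied up the tin the cesium phenoxide of 6 displaces the allylic chloride (bond O1–C2). The closest known reactions are the SnCl4-mediated Hosomi–Sakurai allylation of dithioacetals and of ortho-quinone methides, the use of 2-(chloromethyl)allylsilanes as conjunctive three-carbon reagents, and the intramolecular Williamson ether synthesis; their combination in one flask into a 1-benzoxepine is the untested part. The seven-membered ring closes by a 7-exo-tet SN2 displacement, helped by the two sp2 centres in the tether and by dilution. C5 is formed as a racemate with no controlling element, which is acceptable because step 4 removes this centre. The step needs C-allylation with desilylation (not capture of the beta-silyl cation by the phenol oxygen to a chroman), a single C–S ionisation, and O- over S-alkylation; the small Me3Si group and the chloride supplied by SnCl4 favour desilylation, a second ionisation would give a cation without sulfur stabilisation on a ring deactivated by the ester, and the sulfide of 6 is a far weaker nucleophile than its phenoxide. The benzenethiolate set free by the ionisation would compete with the phenoxide for the allylic chloride once base is added, so MeSO2SMe is present in the second stage to convert it at once into inert methyl phenyl disulfide.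

**Step 3**
Reactants: 7 methyl 3-methylidene-5-(phenylsulfanyl)-2,3,4,5-tetrahydro-1-benzoxepine-7-carboxylate
Product: 8 methyl 5-(benzenesulfinyl)-3-methylidene-2,3,4,5-tetrahydro-1-benzoxepine-7-carboxylate (racemic, mixture of diastereomers at sulfur)
Conditions: NaIO4 (1.1 equiv), MeOH/THF/H2O, 0 → 23 °C
Reagents that add atoms: sodium periodate NaIO4, [Na+].[O-]I(=O)(=O)=O
Why: Periodate oxidation of a sulfide to a sulfoxide is selective for sulfur and stops at the sulfoxide with one equivalent, leaving the alkene, ester and aryl ether alone; the new sulfur stereocentre is not controlled and need not be, since either diastereomer has a C4 hydrogen that can reach the S–O bond.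

**Step 4**
Reactants: 8 methyl 5-(benzenesulfinyl)-3-methylidene-2,3,4,5-tetrahydro-1-benzoxepine-7-carboxylate
Product: 9 methyl 3-methylidene-2,3-dihydro-1-benzoxepine-7-carboxylate
Conditions: NaHCO3 (solid), toluene, 110 °C
Reagents that add atoms: none
Why: Thermal sulfoxide syn-elimination (Ei, five-membered transition state), in which the only beta-hydrogens are on C4 because C5a is aromatic and they are allylic, so the conjugated C4=C5 bond (necessarily cis in the ring) should form under neutral conditions with NaHCO3 buffering the acid that arises when the sulfenic acid self-condenses; the C5 stereocentre disappears here.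

**Step 5**
Reactants: 9 methyl 3-methylidene-2,3-dihydro-1-benzoxepine-7-carboxylate
Product: 10 (3-methylidene-2,3-dihydro-1-benzoxepin-7-yl)methanol
Conditions: iBu2AlH (2.5 equiv), CH2Cl2, −78 → 0 °C; aq. potassium sodium tartrate
Reagents that add atoms: none
Why: Hydride reduction of an aryl ester to the primary alcohol with iBu2AlH (two hydride transfers through the aldehyde), which should not touch the unactivated diene or the aryl ether, and the neutral tartrate work-up spares the acid-sensitive para-alkoxybenzylic alcohol.

**Step 6**
Reactants: 10 (3-methylidene-2,3-dihydro-1-benzoxepin-7-yl)methanol; 11 stearoyl chloride (octadecanoyl chloride, 1.2 equiv)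
Product: 12 (3-methylidene-2,3-dihydro-1-benzoxepin-7-yl)methyl octadecanoate (target)
Conditions: Et3N (2 equiv), DMAP (10 mol %), CH2Cl2, 0 → 23 °C
Reagents that add atoms: none
Why: DMAP-catalysed acylation of a primary alcohol with an acid chloride (nucleophilic catalysis through the N-acylpyridinium ion), with Et3N taking up HCl so that the para-alkoxybenzylic ester and the diene are not exposed to acid.

**Compound list**
1 | methyl 3-formyl-4-hydroxybenzoate | COC(=O)c1ccc(O)c(C=O)c1 | starting material
2 | thiophenol | Sc1ccccc1 | starting material
3 | methyl 3-[bis(phenylsulfanyl)methyl]-4-hydroxybenzoate | COC(=O)c1ccc(O)c(C(Sc2ccccc2)Sc2ccccc2)c1 | intermediate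
4 | [2-(chloromethyl)prop-2-en-1-yl]trimethylsilane | C=C(CCl)C[Si](C)(C)C | starting material
5 | methyl 4-oxo-3-[(phenylsulfanyl)methylidene]cyclohexa-1,5-diene-1-carboxylate (thio-ortho-quinone methide, present under SnCl4 as its O-stannylated thionium form) | COC(=O)C1=CC(=CSc2ccccc2)C(=O)C=C1 | intermediate
6 | methyl 3-[3-(chloromethyl)-1-(phenylsulfanyl)but-3-en-1-yl]-4-hydroxybenzoate (racemic) | COC(=O)c1ccc(O)c(C(Sc2ccccc2)CC(=C)CCl)c1 | intermediate
7 | methyl 3-methylidene-5-(phenylsulfanyl)-2,3,4,5-tetrahydro-1-benzoxepine-7-carboxylate (racemic) | COC(=O)c1ccc2OCC(=C)CC(Sc3ccccc3)c2c1 | intermediate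
8 | methyl 5-(benzenesulfinyl)-3-methylidene-2,3,4,5-tetrahydro-1-benzoxepine-7-carboxylate (racemic, both sulfur epimers) | COC(=O)c1ccc2OCC(=C)CC(S(=O)c3ccccc3)c2c1 | intermediate
9 | methyl 3-methylidene-2,3-dihydro-1-benzoxepine-7-carboxylate | COC(=O)c1ccc2OCC(=C)C=Cc2c1 | intermediate
10 | (3-methylidene-2,3-dihydro-1-benzoxepin-7-yl)methanol | OCc1ccc2OCC(=C)C=Cc2c1 | intermediate
11 | stearoyl chloride (octadecanoyl chloride) | CCCCCCCCCCCCCCCCCC(=O)Cl | starting material
12 | (3-methylidene-2,3-dihydro-1-benzoxepin-7-yl)methyl octadecanoate | C=C1C=Cc2cc(COC(=O)CCCCCCCCCCCCCCCCC)ccc2OC1 | target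

Total step count: 6. Longest linear sequence: 6 steps (from 1).

**Steps most likely to fail**

Step 2 (proposed new method). Three processes may defeat it:
- the phenol oxygen may capture the beta-silyl cation before desilylation;
- HCl formed from the phenol and SnCl4 may protodesilylate the allylsilane;
- tin residues may hold the phenoxide back, so that the ring closure stalls and intermolecular alkylation takes over.

The fallback uses known reactions and reverses the order of bond formation. It sets out from 1, which is O-alkylated with an excess of 3-chloro-2-(chloromethyl)prop-1-ene (C=C(CCl)CCl; K2CO3, DMF) to give methyl 4-{[2-(chloromethyl)prop-2-en-1-yl]oxy}-3-formylbenzoate F1. An intramolecular Nozaki–Hiyama allylation of the aldehyde (CrCl2, THF/DMF, high dilution) should then close the oxepine to methyl 5-hydroxy-3-methylidene-2,3,4,5-tetrahydro-1-benzoxepine-7-carboxylate F2. Dehydration of this benzylic alcohol with the Burgess reagent in warm toluene should give the C4=C5 alkene, and the fallback comes back to the route at 9.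

Step 4. The benzenesulfenic acid released at 110 °C may add back to the diene, or acid formed from it may move the exocyclic double bond into the ring. The fallback avoids a sulfenic acid altogether. It sets out from 7, which is S-methylated with MeOTf in CH2Cl2 to methyl 5-[methyl(phenyl)sulfonio]-3-methylidene-2,3,4,5-tetrahydro-1-benzoxepine-7-carboxylate trifluoromethanesulfonate F3. DBU at room temperature should then eliminate neutral methyl phenyl sulfide across C4–C5, and the fallback comes back to the route at 9.

Step 3. Oxidation of the hindered aryl benzylic sulfide in the aqueous medium may be sluggish, and forcing it may carry some material on to the sulfone, which no longer eliminates thermally. The fallback replaces oxygen transfer by nitrogen transfer, which cannot over-oxidise. It sets out from 7, which with chloramine-T (TsN(Cl)Na, MeOH/CH2Cl2) should give methyl 3-methylidene-5-{S-phenyl-N-[(4-methylphenyl)sulfonyl]sulfinimidoyl}-2,3,4,5-tetrahydro-1-benzoxepine-7-carboxylate F4. This N-tosylsulfilimine should undergo syn-elimination in toluene at about 80 °C, and the fallback comes back to the route at 9.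

**Further compounds**
F1 | step 2 | methyl 4-{[2-(chloromethyl)prop-2-en-1-yl]oxy}-3-formylbenzoate | COC(=O)c1ccc(OCC(=C)CCl)c(C=O)c1
F2 | step 2 | methyl 5-hydroxy-3-methylidene-2,3,4,5-tetrahydro-1-benzoxepine-7-carboxylate (racemic) | COC(=O)c1ccc2OCC(=C)CC(O)c2c1
F3 | step 4 | methyl 5-[methyl(phenyl)sulfonio]-3-methylidene-2,3,4,5-tetrahydro-1-benzoxepine-7-carboxylate trifluoromethanesulfonate | COC(=O)c1ccc2OCC(=C)CC([S+](C)c3ccccc3)c2c1.[O-]S(=O)(=O)C(F)(F)F
F4 | step 3 | methyl 3-methylidene-5-{S-phenyl-N-[(4-methylphenyl)sulfonyl]sulfinimidoyl}-2,3,4,5-tetrahydro-1-benzoxepine-7-carboxylate | COC(=O)c1ccc2OCC(=C)CC(S(=NS(=O)(=O)c3ccc(C)cc3)c3ccccc3)c2c1
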